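The gas feeds G into the liquid at 0.0708 M min⁻¹ while little G is dissolved, and the argument turns on that number.

    Z + G → Z.G (k1 = 7.0 L mol⁻¹ min⁻¹, Ea1 = 59.0 kJ mol⁻¹)
    Z + Z.G ⇌ Z.Z.G, settled at all times (K2 = 0.37 L mol⁻¹, ΔH2 = −9.00 kJ mol⁻¹)
    Z + 2 G → J (k3 = 1.2 L² mol⁻² min⁻¹, Ea3 = 65.0 kJ mol⁻¹)
    D ⇌ G, rate k4*(csat - [G]) (k4 = 1.2 min⁻¹, csat = 59 mM)
    Z + Z.G → L (k5 = 0.16 L mol⁻¹ min⁻¹, Ea5 = 64.0 kJ mol⁻¹)
    (constants at 40 °C)

in all of them: Z 1.5 M; D 59 mM (held); time 20 min

| run | temperature |
|---|---|
| alpha | 85 °C |
| zeta | 40 °C |
| delta | 70 °C |
| eta | 55 °C |

- the flask with the highest share of Z.G in all that became Z.G or J or L ("all alike" if they lie within 1.5 percentage points) (alpha / zeta / delta / eta / all alike)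
- share of Z.G in all that became Z.G or J or L, alpha
- share of Z.G in all that became Z.G or J or L, zeta
- share of Z.G in all that became Z.G or J or L, delta
- share of Z.G in all that became Z.G or J or L, eta

- in percentages every species weighs as the Z in it: one Z.Z.G or L counts as two
- for Z.G the Z.Z.G is counted in
- where a step has two of a species, its rate is k times that concentration squared, and two are used at each turn
- at the start none of G is dissolved
- constants are those at 40 °C; use the activation energies and enthalpies for any other temperature
- in an amount of Z.G, one Z.Z.G counts as one Z.G

Two chemists disagree before any run. The rival reads this as a plain consecutive reaction with G at saturation. Z.G then gains from Z + G and loses to Z + Z.G. Those two rates balance at a Z.G level of 2.58 M in zeta and 2.03 M in alpha. Both levels stand above the charge of Z. So the rival expects Z.G to stay the main product at both ends of the temperature range.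

I hold the other view. The concentration that sets the order of the first step is dissolved G. In zeta at the start, Z removes G at 10.5 min⁻¹, faster than the gas refills it at 1.2 min⁻¹. So G stays low, and gas transfer is the rate-limiting step. Z.G then forms at the supply rate, zero order in Z.

Z.G climbs until its loss to L matches that supply, and it rises further as Z falls. The climb ends when Z is gone. For the level reached I take an estimate, which I call the lid: the square root of the supply divided by the rate constant of the step to L.

That constant grows by a factor of 22 from zeta to alpha. The lid is therefore 0.142 M in alpha, lower than 0.665 M in zeta. While the balance lasts, each unit of supply uses two Z. Alpha's Z should therefore be gone near 10.6 min, earlier than the asked time.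

One L weighs as two Z, so with Z used up the share is the lid over the charge. That gives 9.47% for alpha and 44.3% for zeta. My reckoning stops at these two flasks.

The forecast takes my side of the dispute and names zeta: 9.7% for alpha, 42% for zeta, 15.7% for delta, 26% for eta. In its words, “The coolest flask gives the highest share.” Its zeta stands below my figure, and its alpha above mine.

The simulation gives 9.47% for alpha, 41.0% for zeta, 15.2% for delta and 25.4% for eta, so zeta leads. Alpha has come to rest, with Z at 0% at 20.0 min and the share unchanged at 9.47% after 200 min. Zeta has not. At 20.0 min it holds 5.09% of its Z, and G has recovered to 0.0386 M. That late stretch, with G at 65.3% of saturation, is the rival's ground. Left until 200 min, zeta rises 0.80 percentage points and stays under its lid share of 44.3%, ending at 41.8%.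

The constants used here are those of an exercise, and the outcome is calculated.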